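Your reading falls at 5.0 min, while the gamma run stops at 60.0 s, so you have to solve this flask at both ends, the decay you can see and the stop you cannot, and then join them.

- gamma: substrate 0.15 M (fed, over 8.0 s); coupling partner 0.142 M; protic impurity 0.022 M; initiator 1.5 mM; run made earlier
- flask: substrate 0.15 M (fed, over 8.0 s); coupling partner 0.142 M; protic impurity 0.0450 M; initiator 1.5 mM; time 5.0 min

- gamma (time / s: target / %, substrate / %): 10.0: 6.7, 93.5; 20.0: 15.8, 84.2; 30.0: 24.0, 76.3; 40.0: 31.0, 69.1; 50.0: 37.6, 62.3; 60.0: 42.6, 57.8

(readings scatter by 0.3 percentage points)

- no earlier run changes the charge of protic impurity; that part of a forecast is a guess

* how much target the flask holds at 5.0 min, in percent of the substrate charged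
* how much substrate the flask holds at 5.0 min, in percent of the substrate charged
* concentration of coupling partner at 5.0 min, in M

Take the early end first. In the gamma run, target and substrate add up to 100% of the charge at 60.0 s, so no side loss of substrate shows. From 10.0 s on, after the feed, the gamma readings give a first-order constant of 0.00962 /s for the substrate. Carried to 5.0 min, that reckoning leaves 5.58% of the substrate.

The objection is that each target should cost one coupling partner. By 60.0 s of the gamma run that count has used 45.0% of the partner's charge, yet the constant read from its readings went from 0.0102 /s to 0.00926 /s. So the curve gives little warning, and the late end must come from counting.

The partner's charge is 94.7% of the substrate charge. If each protic impurity destroys one partner, which no run tests, there remains the partner budget, the charge of coupling partner less that of protic impurity, as a fraction of the substrate charged: 64.7%. In this flask that makes the coupling partner the limiting reagent of the reckoning.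

But the impurity may not finish its work, so you take the budget as a low estimate of the target and the partner's charge as a high one. Carried on at the gamma constant, the reckoned decay comes down to the budget at 1.80 min, earlier than the reading. You therefore commit to target somewhat above the budget, substrate as the remainder and a small remainder of coupling partner.

The forecast, which differs from this, gives 78% target, 22% substrate and 0.025 M partner, on its guess about the impurity, "I guess it retards a chain or catalyst roughly inversely".

The flask gives 69.8% target, 29.5% substrate and 0.00400 M coupling partner.

    initiator → 2 initiating radical (k = 0.00240 /s)
    substrate + initiating radical → capped initiator + first chain carrier (k = 1.70 × 10⁶ /M/s)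
    coupling partner + first chain carrier ⇌ target + second chain carrier (K = 0.230, k = 68000 /M/s)
    substrate + second chain carrier → released group + first chain carrier (k = 1.90 × 10⁵ /M/s)
    2 first chain carrier → ended chains A (k = 8.90 × 10⁶ /M/s)
    2 second chain carrier → ended chains B (k = 1.00 × 10⁹ /M/s)
    coupling partner + protic impurity → quenched reagent (k = 0.140 /M/s)

In this flask target stands 5.1 percentage points above the budget, with 26% of the impurity still unbound at 5.00 min. With the partner's level held, the same run gives 93.1% target, so the falling partner, down to 2.8% of its charge, is the main reason for the 69.8%. In the neighbour flask with 0.26 M of substrate, the budget is 37.3%. Counting the 0.0262 M of quenched reagent actually formed there instead of the impurity's charge raises it to 44.5%, and that flask holds 44.4% target with 0.25% of its partner left.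

The readings come from a simulation with constants of no real substance, noise included.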